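I began with the gap.

| setting | dusk | winter | flask |
|---|---|---|---|
| Q | 0.80 M | 0.80 M | 0.80 M |
| J | 1.6 M | 2.4 M | 1.60 M |
| E | 0.80 mM | 0.80 mM | 0.80 mM |
| G | 3.2 mM | 3.2 mM | 3.2 mM |
| remark | the very flask that is asked about, followed so far | run made earlier |  |

| run | time / min | Z / % | Q / % |
|---|---|---|---|
| dusk | 8.00 | 0.3 | 97.8 |
| dusk | 25.0 | 0 | 93.9 |
| dusk | 40.0 | 0.6 | 89.9 |
| dusk | 60.0 | 1.7 | 86.9 |
| dusk | 90.0 | 4.5 | 80.1 |
| winter | 20.0 | 0.5 | 95.0 |
| winter | 40.0 | 1.0 | 90.5 |
| winter | 60.0 | 2.1 | 85.3 |
| winter | 80.0 | 4.0 | 82.7 |
| winter | 90.0 | 4.6 | 81.4 |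

(readings scatter by 0.5 percentage points)

- no earlier run changes the charge of E; that part of a forecast is a guess

* apparent order in J when 20% of the Q are converted (percent change of the rate of making Z for one percent more J charged)
* apparent order in E when 20% of the Q are converted (percent change of the rate of making Z for one percent more E charged)

Where had the lost Q gone? In the dusk flask at 90.0 min, Q read 80.1%, close to the conversion asked about, and Z read 4.5%. That left 15.4% of the charge unaccounted for. I call this fraction of the Q charged, neither Q nor Z, the gap. It read 3.42 times Z, so I took it as the stock that Z is made from.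

Did more J drain that stock faster? The winter flask, with 1.50 times the J, read a gap of 14.0% and Z of 4.6% at the same time. From the two Z readings I reckoned an order in J of 0.0542, give or take 0.388, so my margin was wider than the number itself.

What of E? Neither run changed it, so I had no reading and committed to no number.

The forecast gave 0.1 in J and 0.6 in E, saying “So the J order is near zero”.

The flask gave 0.53 in J and 1.2 in E.

    J + L → E + Z (k = 0.660 /M/s)
    E + G ⇌ X, settled at all times (K = 2400 /M)
    E + D ⇌ L (K = 0.990 /M, k = 1.90 /M/s)
    Q + E ⇌ E + D (K = 1.60, k = 0.380 /M/s)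

On J the two parted by a factor of 5.30. With the reverse step from L to E + D taken away, the simulated run gives a J order of 0.030 instead of 0.53, the largest single effect on it: L either falls back to D or meets J. Z made at 0.0347 M/h from the gap in this dusk flask means a drain of 0.281 /h. In the winter flask the order puts the rate of making Z at about 0.0429 M/h, and over its read gap of 14.0% that means a drain of about 0.383 /h.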